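Amounts first: noon and summer carry the same free monomer and protic impurity and differ in initiator.

| setting | noon | summer |
|---|---|---|
| free monomer | 1.5 M | 1.5 M |
| protic impurity | 1.50 M | 1.50 M |
| initiator | 33 mM | 60 mM |
| time | 20 h | 20 h |

    initiator → 2 initiating radical (k1 = 5.71 × 10⁻⁵ s⁻¹)
    free monomer + initiating radical → growing radical + monomer in chains (k2 = 57900 M⁻¹ s⁻¹)
    free monomer + growing radical → monomer in chains + growing radical, rate k3*[growing radical]*[free monomer] (k3 = 786 M⁻¹ s⁻¹)
    2 growing radical → dead chain (k4 = 9.1 × 10⁸ M⁻¹ s⁻¹)
    protic impurity + free monomer → quenched substrate (k5 = 1.27 × 10⁻⁵ M⁻¹ s⁻¹)

- where a step has two of a species, its rate is k times that concentration squared, and two are used at each turn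
- the average divides the monomer in chains by the number of chains, living and dead together; two radicals that join make one chain
- run time (noon): 20 h

- which of the two ends with the longer chains by the average number of monomer units in a chain (living and dead chains, two that joined counted as one) ("neither" if they lie within 10%) (noon / summer / neither)
- average number of monomer units in a chain (living and dead chains, two that joined counted as one) at the end, noon
- average number of monomer units in a chain (living and dead chains, two that joined counted as one) at the end, summer

The initiator gives the denominator. Each one makes two radicals and two radicals join into one chain, so chains per initiator charged equal the part spent in the run, my chain yield 98.4%. That makes 0.0325 M of chains in noon and 0.0590 M in summer; the living ones, about 4.55 × 10⁻⁸ M at the start of noon, count for little.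

Now the bound from above. Growing radical rests at its quasi-steady level, where pairs die as fast as they form, and it decays at half the initiator's rate. Integrated over the run, the pseudo-first-order chain step has the exponent 1.09 in noon and 1.47 in summer. Unopposed, and with the 2 units that initiation puts in each chain, this caps the length at 32.7 in noon and 21.6 in summer.

From below, the quench with protic impurity held at its charge has the exponent 1.37. Growing radical falls off faster than protic impurity does even at the full charge of free monomer, so the chain step's share of lost free monomer is at least its share of the exponents. That gives 19.9 in noon and 13.4 in summer.

The brackets overlap, so my hand proves no order. But from noon to summer chains rise 1.82-fold and the exponent 1.35-fold, and the middles are 26.3 and 17.5: I commit to noon.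

The forecast says noon, with 25 (23.5 to 26.5) for noon and 16.5 (15.5 to 17.5) for summer, on the same count: “Each initiator gives one final chain”. Both figures lie inside my brackets , and below my middles .

The flask gives noon, with 24.6 in noon and 16.3 in summer, each inside its bracket .

The initiator's half-life of 3.4 h is far shorter than the 20 h run, and 1.6% of it is left in noon, 1.6% in summer. Take summer's recipe with 0.036 M of initiator: the yield gives 0.0354 M of chains, and its 54.8% of the charge in chains makes 23.2 units per chain. That flask stands at 23.2, and beside noon it reads neither, inside the margin of 10%, with noon ahead by 5.69%.

The numbers of this flask are those of an exercise.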